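Both oxygen heterocycles of the target share one pattern. The pyran O and an Ar–CH2 sit on adjacent tropolone carbons (C4, C5) and are bridged by two sp3 chain carbons (O–CH and CH2 or CHCH3). That pattern is the footprint of an O=C–C=CH2 heterodiene on an alkene. Retro-[4+2] at both rings therefore gives two copies of one tropolone o-quinone methide plus all-E nona-1,3,5,7-tetraene, whose inner diene remains as linker. A single chiral-acid-catalysed operation joins the three pieces, closes both pyrans, makes two C–C and two C–O bonds and sets all three stereocentres. The methide precursor is 2,4-dihydroxy-5-(hydroxymethyl)-6-methyltropone.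

Key step: step 10

Assumption: the sense of induction of the chiral acid cannot be foretold for this new substrate class, so the (R)-configured catalyst is written and its mirror image is to be used if a trial run leads to the (S,S,S) series; the bicyclic intermediates ahead of the tropolone are racemic (one enantiomer drawn), tropone rings are numbered from C1 = C=O, and the chain keeps the tetraene numbering C1–C9 (C2 and C7 = O–CH, C8 = CHCH3).

Step 1
Reactants: 1 2-methylanisole
Product: 2 1-methoxy-2-methylcyclohexa-1,4-diene
Conditions: Li, NH3(l), THF, t-BuOH, −78 → −33 °C; H2O, pentane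
Reagents that add atoms: none
Why: Birch reduction, in which the ring is protonated ortho and meta to each donor, so the OMe- and CH3-bearing carbons both stay sp2 and the unconjugated diene with a tetrasubstituted enol ether should result; no stereocentre is formed.

Step 2
Reactants: 2 1-methoxy-2-methylcyclohexa-1,4-diene; 3 bromoform
Product: 5 rac-7,7-dibromo-1-methoxy-6-methylbicyclo[4.1.0]hept-3-ene (cis-fused), via dibromocarbene 4 (not isolated)
Conditions: CHBr3 (1.1 equiv), KOt-Bu, pentane, −10 → 0 °C
Reagents that add atoms: bromoform 3, BrC(Br)Br
Why: Cheletropic [2+1] addition of the electrophilic singlet carbene, which should pick the oxygen-activated tetrasubstituted C=C over the plain disubstituted one; the concerted syn addition can only give the cis ring fusion, as a racemate.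

Step 3
Reactants: 5 rac-7,7-dibromo-1-methoxy-6-methylbicyclo[4.1.0]hept-3-ene
Product: 6 rac-7,7-dibromo-1-methoxy-6-methylbicyclo[4.1.0]heptane-3,4-diol (cis-diol on the face opposite to the CBr2 bridge)
Conditions: OsO4 (2 mol %), N-methylmorpholine N-oxide, acetone–H2O, rt
Reagents that add atoms: OsO4 (oxygen carrier), O=[Os](=O)(=O)=O; N-methylmorpholine N-oxide, C[N+]1([O-])CCOCC1; water, O
Why: Catalytic OsO4/NMO syn-dihydroxylation of the only remaining alkene, expected from the face away from the endo bromine; both carbinol centres are erased in step 4, so their configuration has no consequence.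

Step 4
Reactants: 6 rac-7,7-dibromo-1-methoxy-6-methylbicyclo[4.1.0]heptane-3,4-diol
Product: 8 5-bromo-2-hydroxy-4-methoxy-6-methylcyclohepta-2,4,6-trien-1-one (bromotropolone), via 1,2-dione 7 (not isolated)
Conditions: (CF3CO)2O, DMSO, CH2Cl2, −78 °C; Et3N, −78 °C → rt
Reagents that add atoms: none
Why: A double Swern-type oxidation gives dione 7, whose enolate next to C–OMe should trigger a Grob-type opening of the central cyclopropane bond with loss of bromide, and tautomerisation then gives the aromatic tropolone with the former CBr2 carbon lying between C–OMe and C–CH3; all stereocentres vanish.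

Step 5
Reactants: 8 5-bromo-2-hydroxy-4-methoxy-6-methyltropone
Product: 9 5-bromo-2,4-dimethoxy-6-methyltropone and 10 5-bromo-2,6-dimethoxy-4-methyltropone (the two O-methyl regioisomers, carried on together)
Conditions: MeI, K2CO3, acetone, reflux
Reagents that add atoms: iodomethane, CI
Why: Williamson O-alkylation of the tropolonate, which removes the chelating anionic hydroxy-ketone that would bind palladium and slow oxidative addition; methylation at either oxygen is harmless because both isomers converge in step 7.

Step 6
Reactants: 9 5-bromo-2,4-dimethoxy-6-methyltropone and 10 5-bromo-2,6-dimethoxy-4-methyltropone; 11 carbon monoxide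
Product: 12 5-(methoxycarbonyl)-2,4-dimethoxy-6-methyltropone and 13 5-(methoxycarbonyl)-2,6-dimethoxy-4-methyltropone
Conditions: CO (1 atm), Pd(OAc)2 (5 mol %), 4,5-bis(diphenylphosphino)-9,9-dimethylxanthene (10 mol %), Et3N, MeOH–DMF, 75 °C
Reagents that add atoms: carbon monoxide 11, [C-]#[O+]; methanol, CO
Why: Palladium-catalysed alkoxycarbonylation (oxidative addition of zerovalent palladium, CO insertion, methanolysis of the acyl complex), a reaction type established for bromotropolone ethers, run with a wide-bite-angle ligand that tolerates flanked bromides at low CO pressure.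

Step 7
Reactants: 12 5-(methoxycarbonyl)-2,4-dimethoxy-6-methyltropone and 13 5-(methoxycarbonyl)-2,6-dimethoxy-4-methyltropone
Product: 14 methyl 2,4-dihydroxy-7-methyl-5-oxocyclohepta-1,3,6-triene-1-carboxylate (5-methoxycarbonyl-4-hydroxy-6-methyltropolone)
Conditions: BCl3 (5 equiv), CH2Cl2, −78 °C → rt; H2O
Reagents that add atoms: none
Why: Chelation-assisted Lewis-acid ether cleavage, in which boron binds the ring C=O beside one OMe and the ester C=O beside the other and chloride removes each methyl by SN2 while the hindered ester should survive; unmasking here spares the later acid-labile CH2OH any hydrolysis conditions.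

Step 8
Reactants: 14 5-methoxycarbonyl-4-hydroxy-6-methyltropolone
Product: 15 2,4-dihydroxy-5-(hydroxymethyl)-6-methylcyclohepta-2,4,6-trien-1-one
Conditions: i-Bu2AlH (6 equiv), THF–CH2Cl2, −78 → −20 °C; aq. potassium sodium tartrate, citric acid to pH 5, 0 °C
Reagents that add atoms: none
Why: Ester-to-alcohol reduction with i-Bu2AlH, whose first two equivalents turn both acidic OH groups into O–Al(i-Bu)2, so that the ring is masked as an electron-rich aluminium tropolonate that resists hydride addition while the C4–O–Al unit chelates and activates the ester; the cold buffered work-up should free 15 without ionising it.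

Step 9
Reactants: 16 (2E,4E)-hexa-2,4-dienal (sorbaldehyde); 17 diethyl allylphosphonate
Product: 20 (3E,5E,7E)-nona-1,3,5,7-tetraene, via lithiated allylphosphonate 18 (not isolated), via 3E/3Z tetraene mixture 19 (not isolated)
Conditions: 17, n-BuLi, THF–DMPU, −78 °C; 16, −78 °C → rt; pentane extract, I2 (2 mol %), daylight, rt; aq. Na2S2O3, basic alumina; kept as a cold toluene stock solution with BHT under Ar
Reagents that add atoms: diethyl allylphosphonate 17, C=CCP(=O)(OCC)OCC
Why: Horner–Wadsworth–Emmons olefination, in which DMPU steers the allyl anion to react through its α-carbon and mainly the E alkene should form, followed by reversible iodine-atom addition that equilibrates residual 3Z isomer to the thermodynamically preferred all-E tetraene.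

Step 10
Reactants: 15 2,4-dihydroxy-5-(hydroxymethyl)-6-methyltropone (2.3 equiv); 20 (3E,5E,7E)-nona-1,3,5,7-tetraene (1 equiv)
Product: 23 CNP0332980.1, (2R,3R)-8-hydroxy-2-{(1E,3E)-4-[(2R)-8-hydroxy-5-methyl-7-oxo-2,3,4,7-tetrahydrocyclohepta[b]pyran-2-yl]buta-1,3-dien-1-yl}-3,5-dimethyl-3,4-dihydrocyclohepta[b]pyran-7(2H)-one, via tropolone o-quinone methide 21 (not isolated), via vinyl-end monoadduct 22 (not isolated)
Conditions: (R)-3,3'-bis(2,4,6-triisopropylphenyl)-1,1'-binaphthyl-2,2'-diyl N-(trifluoromethanesulfonyl)phosphoramide (10 mol %), 5 Å MS, BHT (trace), CH2Cl2–PhMe, −40 → −10 °C, dark, Ar, 15 added in portions; solid NaHCO3 at low temperature; reversed-phase HPLC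
Reagents that add atoms: none
Why: Proposed new method: the acid protonates the CH2OH of 15, water leaves with push from the C4–OH, and the methide 21 stays hydrogen-bonded to the chiral acid through its C4 carbonyl (plausibly also through the tropolone OH), after which its exocyclic CH2 bonds to a chain terminus while the C4 oxygen closes on the neighbouring carbon of the polyenyl-stabilised partial cation, an asynchronous inverse-electron-demand hetero-Diels–Alder reaction driven by the return of tropolone aromaticity. The closest known reaction types are the thermal cycloaddition of tropolone o-quinone methides to humulene-type alkenes, double addition included, and the chiral N-triflylphosphoramide- or phosphoric-acid-catalysed [4+2] of benzenoid o-quinone methides, released in situ from o-hydroxybenzyl alcohols, with styrenes and other unactivated alkenes; neither has been run enantioselectively on a tropolone methide or twice on one polyene. Ring B (methide CH2 to C1, O to C2) and ring A (methide CH2 to C8, O to C7) are each closed as six-membered rings by an intermolecular two-bond [4+2] closure, the unhindered vinyl end being expected to react first to give 22. C2 and C7 are fixed by the alkene face that the catalyst-bound methide accepts, so the pocket has to control both the open face of the methide and the exo or endo placement of the polyenyl chain, and the same catalyst acting independently at both ends should give the like (2R,7R) pair, while C8 follows from C7 because addition across the (E)-propenyl bond is suprafacial (CH3 trans to dienyl, 8R). The step needs terminal-over-internal site selectivity and O-to-internal-carbon regiochemistry, which the substrate secures because only attack at C1 or C8 spreads the charge over all remaining double bonds and meets the least steric demand, because closure to a six-membered ring outruns capture at the remote cation termini, and because the much more basic tropolone carbonyls level the acid and so spare the tetraene from protonation. The unlike (2S,7R,8R) and (2R,7S,8S) isomers are removed by HPLC, and since a minor-face event at one end mostly ends up in these diastereomers, the enantiomeric purity of 23 should exceed that of a single cycloaddition.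

Compound list
1 | 2-methylanisole | COc1ccccc1C | starting material
2 | 1-methoxy-2-methylcyclohexa-1,4-diene | COC1=C(C)CC=CC1 | intermediate
3 | bromoform | BrC(Br)Br | starting material
4 | dibromocarbene (not isolated) | Br[C]Br | intermediate
5 | rac-7,7-dibromo-1-methoxy-6-methylbicyclo[4.1.0]hept-3-ene, cis-fused | CO[C@]12CC=CC[C@@]1(C)C2(Br)Br | intermediate
6 | rac-7,7-dibromo-1-methoxy-6-methylbicyclo[4.1.0]heptane-3,4-diol, cis-diol anti to the CBr2 bridge | CO[C@]12C[C@H](O)[C@H](O)C[C@@]1(C)C2(Br)Br | intermediate
7 | rac-7,7-dibromo-1-methoxy-6-methylbicyclo[4.1.0]heptane-3,4-dione (not isolated) | CO[C@]12CC(=O)C(=O)C[C@@]1(C)C2(Br)Br | intermediate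
8 | 5-bromo-2-hydroxy-4-methoxy-6-methylcyclohepta-2,4,6-trien-1-one | COc1cc(O)c(=O)cc(C)c1Br | intermediate
9 | 5-bromo-2,4-dimethoxy-6-methyltropone | COc1cc(OC)c(=O)cc(C)c1Br | intermediate
10 | 5-bromo-2,6-dimethoxy-4-methyltropone (O-methyl regioisomer of 9) | COc1cc(C)c(Br)c(OC)cc1=O | intermediate
11 | carbon monoxide | [C-]#[O+] | starting material
12 | 5-(methoxycarbonyl)-2,4-dimethoxy-6-methyltropone | COC(=O)c1c(C)cc(=O)c(OC)cc1OC | intermediate
13 | 5-(methoxycarbonyl)-2,6-dimethoxy-4-methyltropone (O-methyl regioisomer of 12) | COC(=O)c1c(C)cc(OC)c(=O)cc1OC | intermediate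
14 | methyl 2,4-dihydroxy-7-methyl-5-oxocyclohepta-1,3,6-triene-1-carboxylate | COC(=O)c1c(C)cc(=O)c(O)cc1O | intermediate
15 | 2,4-dihydroxy-5-(hydroxymethyl)-6-methylcyclohepta-2,4,6-trien-1-one | Cc1cc(=O)c(O)cc(O)c1CO | intermediate
16 | (2E,4E)-hexa-2,4-dienal | C/C=C/C=C/C=O | starting material
17 | diethyl allylphosphonate | C=CCP(=O)(OCC)OCC | starting material
18 | lithiated diethyl allylphosphonate (not isolated) | [Li+].C=C[CH-]P(=O)(OCC)OCC | intermediate
19 | (5E,7E)-nona-1,3,5,7-tetraene, 3E/3Z mixture (not isolated) | C=CC=C/C=C/C=C/C | intermediate
20 | (3E,5E,7E)-nona-1,3,5,7-tetraene | C=C/C=C/C=C/C=C/C | intermediate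
21 | 2-hydroxy-6-methyl-5-methylidenecyclohepta-2,6-diene-1,4-dione, tropolone o-quinone methide (not isolated) | C=C1C(C)=CC(=O)C(O)=CC1=O | intermediate
22 | (2R)-2-[(1E,3E,5E)-hepta-1,3,5-trien-1-yl]-8-hydroxy-5-methyl-3,4-dihydrocyclohepta[b]pyran-7(2H)-one (not isolated) | C/C=C/C=C/C=C/[C@H]1CCc2c(C)cc(=O)c(O)cc2O1 | intermediate
23 | CNP0332980.1, (2R,7R,8R) in chain numbering; ring A trans-2,3-disubstituted, ring B 2-substituted, (E,E)-butadiene linker | Cc1cc(=O)c(O)cc2c1C[C@@H](C)[C@H](/C=C/C=C/[C@H]1CCc3c(C)cc(=O)c(O)cc3O1)O2 | target

Total steps: 10. Longest linear sequence: 9 (steps 1–8 and 10); step 9 is the convergent branch.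

Steps most likely to fail

1. Step 10.
- What may go wrong:
  - poor face discrimination at one terminus;
  - attack of the second methide at C3 of the monoadduct instead of C8;
  - acid-triggered oligomerisation of the polyene;
  - self-condensation of the methide;
  - re-ionisation of the doubly allylic C–O bonds with loss of configuration.
- The fallback gives up catalyst control. It uses the known thermal mode of tropolone methide cycloaddition, followed by resolution. It sets out from 15 and 20 and comes back at 23.
- Heating excess 15 with 20 in toluene at about 100 °C in a sealed vessel with BHT should release 21 without acid. Ring A should still be trans, because the addition stays suprafacial.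
- The expected products are two racemic pairs. The like pair is 23 and the (2S,7S,8S)-enantiomer F1. The unlike pair is the (2S,7R,8R)-diastereomer F2 and the (2R,7S,8S)-diastereomer F3.
- Reversed-phase HPLC removes F2 and F3. Preparative HPLC on an amylose tris(3,5-dimethylphenylcarbamate) phase then separates 23 from F1.

2. Step 8.
- What may go wrong:
  - expulsion of the aluminium alkoxide from the very electron-rich ring followed by a further hydride transfer, which over-reduces CH2OH to CH3;
  - hydride addition to the ring;
  - incomplete release of the product from aluminium.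
- The fallback brings the carbon in at the aldehyde level, so that only one mild borohydride transfer is needed. It sets out from 9 and 10 and comes back at 15.
- Reductive carbonylation (Pd(OAc)2, di(1-adamantyl)-n-butylphosphine, CO/H2, TMEDA, toluene, 100 °C) should give 5-formyl-2,4-dimethoxy-6-methyltropone F4 and 5-formyl-2,6-dimethoxy-4-methyltropone F5.
- BCl3 in CH2Cl2 converges both on 5-formyl-2,4-dihydroxy-6-methyltropone F6.
- NaBH4 in MeOH–aq. NaOH at 0 °C, followed by acidification to pH 5, reduces the aldehyde of the unreactive tropolonate to give 15.

3. Step 6.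
- What may go wrong: slow insertion of CO-ligated zerovalent palladium into the C–Br bond flanked by OMe and CH3, with hydrodebromination taking over.
- The fallback forms the C–C bond by a CO-free cross-coupling and adjusts the oxidation level afterwards. It sets out from 9 and 10 and comes back at 12 and 13.
- Stille coupling with tributyl(vinyl)stannane (Pd(PPh3)4, toluene, 100 °C) should give 2,4-dimethoxy-6-methyl-5-vinyltropone F7 and 2,6-dimethoxy-4-methyl-5-vinyltropone F8.
- Oxidative cleavage of the twisted, styrene-like vinyl group with OsO4 (cat.) and KHSO5 in DMF gives 2,4-dimethoxy-6-methyl-1-oxocyclohepta-2,4,6-triene-5-carboxylic acid F9 and its 2,6-dimethoxy-4-methyl regioisomer F10.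
- MeI and K2CO3 in DMF esterify these to 12 and 13.

Further compounds
F1 | step 10 | (2S,7S,8S)-enantiomer of 23 | Cc1cc(=O)c(O)cc2c1C[C@H](C)[C@@H](/C=C/C=C/[C@@H]1CCc3c(C)cc(=O)c(O)cc3O1)O2
F2 | step 10 | (2S,7R,8R)-diastereomer of 23 | Cc1cc(=O)c(O)cc2c1C[C@@H](C)[C@H](/C=C/C=C/[C@@H]1CCc3c(C)cc(=O)c(O)cc3O1)O2
F3 | step 10 | (2R,7S,8S)-diastereomer of 23 | Cc1cc(=O)c(O)cc2c1C[C@H](C)[C@@H](/C=C/C=C/[C@H]1CCc3c(C)cc(=O)c(O)cc3O1)O2
F4 | step 8 | 5-formyl-2,4-dimethoxy-6-methyltropone | COc1cc(OC)c(=O)cc(C)c1C=O
F5 | step 8 | 5-formyl-2,6-dimethoxy-4-methyltropone | COc1cc(C)c(C=O)c(OC)cc1=O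
F6 | step 8 | 5-formyl-2,4-dihydroxy-6-methyltropone | Cc1cc(=O)c(O)cc(O)c1C=O
F7 | step 6 | 2,4-dimethoxy-6-methyl-5-vinyltropone | COc1cc(OC)c(=O)cc(C)c1C=C
F8 | step 6 | 2,6-dimethoxy-4-methyl-5-vinyltropone | COc1cc(C)c(C=C)c(OC)cc1=O
F9 | step 6 | 2,4-dimethoxy-6-methyl-1-oxocyclohepta-2,4,6-triene-5-carboxylic acid | COc1cc(OC)c(=O)cc(C)c1C(=O)O
F10 | step 6 | 2,6-dimethoxy-4-methyl-1-oxocyclohepta-2,4,6-triene-5-carboxylic acid | COc1cc(C)c(C(=O)O)c(OC)cc1=O
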